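The rate constants come from no measurement.

Bis adduct takes two reagent per substrate, so this flask, with one equivalent, cannot hold more than 50.0% of its substrate as bis adduct.

substrate 20 mM; reagent 20.0 mM (in portions, 3); time 15 d; the portions of reagent follow each other after 3.0 h, the first at the start

    reagent + bis adduct → triple product (k1 = 0.0043 M⁻¹ min⁻¹)
    reagent + first product → bis adduct (k2 = 0.31 M⁻¹ min⁻¹)
    reagent + triple product → tetra adduct (k3 = 0.038 M⁻¹ min⁻¹)
    substrate + reagent → first product (k4 = 0.10 M⁻¹ min⁻¹)
    substrate + triple product → side product (k5 = 0.064 M⁻¹ min⁻¹)

* how much of the substrate has reacted by 15 d
* how much bis adduct there is at 15 d, in percent of the substrate charged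

- percentages count the substrate that a species holds: one side product counts as two
- run time (flask): 15 d

I kept the books on the reagent, the limiting reagent here, and closed them at zero reagent, because the half-life of substrate by its own step at full charge, 0.24 d, is short against 15 d. The first entry was reagent taken by substrate, the second reagent taken by first product. Reagent stands in both rates and cancels from their ratio, so the portions did not enter my reckoning. What entered was the selectivity factor S, the first-product constant over the substrate constant, 3.10. With a the share of substrate left, the share as first product is m = (a − a^S)/(S − 1). Bis adduct is conversion minus m, and at one equivalent the books close when conversion plus bis adduct equals the charge, which makes bis adduct equal to a. With S rounded to 3, I got a = 41.4%, so conversion 58.6%.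

The third entry was the small one, reagent taken by bis adduct. Its constant is 0.0430 of the substrate constant, the exposure to reagent in substrate units is ln(1/a), and I took bis adduct at a mean of 0.5 its final share. That leak came to 0.785%, so I committed to 40.6% bis adduct, less than the forecast's 40.8%. The forecast gave 58.6% conversion, holding that “dosing hardly alters their selectivity”.

The simulation gave 58.6% conversion and 40.6% bis adduct. In the flask, substrate and first product took reagent while it lasted: at 0.250 d, just before the last portion, reagent stood at 36.0% of its charge with 7.55% bis adduct, and at 0.750 d bis adduct stood at 33.7%. From 7.50 d on, with 0% reagent, bis adduct stood at 40.6%. S applied to the 41.4% substrate left gives 16.6% first product, and the flask held 16.7%. The neighbour flask with 8.0 mM reagent kept 71.4% substrate, from which S gives 17.2% first product, and it held 17.2%.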